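**Plan**

- Retrosynthesis: the two O–CH3 bonds at the C7 and C4' oxygens are cut first, then the four aryl C–O bonds at C6, C8, C3' and C5' are cut together to four C–Br bonds, and these in turn to C–H bonds of a commercial isoflavone.
- Forward: no ring is built. Rings A, B and C are bought as daidzein 1. Bromine 2 marks the four carbons ortho to its two phenols (tetrabromide 3). Sodium methoxide 4 with CuBr exchanges all four bromides (through phenoxides 5 and 6) to give bis-phenol 7. Iodomethane 8 caps both phenols to give target 9.
- Enabling feature: in the target the C7 oxygen of ring A and the C4' oxygen of ring B each sit between two methoxy-bearing carbons (C6/C8 and C3'/C5'). These four carbons are the ortho positions of the two hydroxyl groups of daidzein.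
- Stereochemistry: none to set; the target has no stereocentre and no stereogenic double bond.

Key step: step 2

Remark: positions follow isoflavone numbering (O1, C2, C3, C4=O, ring A C5 to C8, ring B primed); NaOMe is used as a dry commercial solution in methanol.

**Step 1**
Reactants: 1 daidzein (7-hydroxy-3-(4-hydroxyphenyl)chromen-4-one); 2 bromine
Product: 3 6,8-dibromo-3-(3,5-dibromo-4-hydroxyphenyl)-7-hydroxychromen-4-one
Conditions: Br2 (4.5 equiv), AcOH, 25 to 60 °C; aq. NaHSO3 quench
Reagents that add atoms: bromine, BrBr
Why: Electrophilic aromatic bromination is directed by the two free phenols to their four ortho carbons (C6 and C8 on ring A, C3' and C5' on ring B), the para positions being blocked by the ring fusion and by the bond to C3, while the electron-poor C2–C3 double bond of the pyranone and the hydrogens at C5, C2' and C6' meta to the hydroxyl groups should remain untouched.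

**Step 2**
Reactants: 3 6,8-dibromo-3-(3,5-dibromo-4-hydroxyphenyl)-7-hydroxychromen-4-one; 4 sodium methoxide
Product: 7 7-hydroxy-3-(4-hydroxy-3,5-dimethoxyphenyl)-6,8-dimethoxychromen-4-one, via tetrabromide disodium bis-phenoxide 5 (not isolated), via tetramethoxy disodium bis-phenoxide 6 (not isolated)
Conditions: NaOMe (14 equiv, dry, in MeOH), CuBr (0.4 equiv), DMF, 110 °C, N2; then aq. HCl, 25 °C
Reagents that add atoms: sodium methoxide, [Na+].[O-]C
Why: Excess NaOMe first converts 3 into bis-phenoxide 5, and the monovalent copper methoxide formed from CuBr and NaOMe then adds oxidatively to each aryl C–Br bond, the resulting trivalent aryl copper methoxide eliminating reductively to forge the aryl–OMe bond and regenerate monovalent copper; four such cycles give 6, which aqueous HCl protonates to 7. The closest known reaction type is the Ullmann-type copper-catalysed methoxylation of ortho-bromophenols with NaOMe in MeOH/DMF, the process that turns 5-bromovanillin into syringaldehyde and that is compatible with a neighbouring phenoxide. No ring is closed and no stereocentre is created; the step forms only the four C–O bonds at C6, C8, C3' and C5'. The selectivity required is substitution at the four C–Br bonds in preference to attack of methoxide at C2 of ring C, and it is secured by the C7 phenoxide, which is para to the C4 acyl carbon and so forms a vinylogous carboxylate that lowers the electrophilicity of the pyranone. As a second safeguard the methoxide is kept free of hydroxide, so that any adduct at C2 can only open to an enol ether or acetal that cannot lose C2 as formate and that should reclose to the chromone in the acidic work-up. Air is excluded so that the copper stays monovalent and the electron-rich phenoxides are not oxidised.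

**Step 3**
Reactants: 7 7-hydroxy-3-(4-hydroxy-3,5-dimethoxyphenyl)-6,8-dimethoxychromen-4-one; 8 iodomethane
Product: 9 6,7,8-trimethoxy-3-(3,4,5-trimethoxyphenyl)chromen-4-one
Conditions: MeI (6 equiv), K2CO3 (5 equiv), acetone, reflux
Reagents that add atoms: iodomethane, CI
Why: In this Williamson ether synthesis K2CO3 deprotonates both phenols and the phenoxides displace iodide from iodomethane by SN2, and since the molecule holds no other nucleophilic or base-labile site under these mild conditions only the C7 and C4' oxygens should be alkylated.

**Compound list**

1 | daidzein (7-hydroxy-3-(4-hydroxyphenyl)chromen-4-one) | O=c1c(-c2ccc(O)cc2)coc2cc(O)ccc12 | starting material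
2 | bromine | BrBr | starting material
3 | 6,8-dibromo-3-(3,5-dibromo-4-hydroxyphenyl)-7-hydroxychromen-4-one | O=c1c(-c2cc(Br)c(O)c(Br)c2)coc2c(Br)c(O)c(Br)cc12 | intermediate
4 | sodium methoxide | [Na+].[O-]C | starting material
5 | disodium bis-phenoxide of 3, formed in the flask (disodium 6,8-dibromo-3-(3,5-dibromo-4-oxidophenyl)-4-oxochromen-7-olate) | O=c1c(-c2cc(Br)c([O-])c(Br)c2)coc2c(Br)c([O-])c(Br)cc12.[Na+].[Na+] | intermediate
6 | disodium bis-phenoxide of 7, formed in the flask (disodium 3-(3,5-dimethoxy-4-oxidophenyl)-6,8-dimethoxy-4-oxochromen-7-olate) | COc1cc(-c2coc3c(OC)c([O-])c(OC)cc3c2=O)cc(OC)c1[O-].[Na+].[Na+] | intermediate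
7 | 7-hydroxy-3-(4-hydroxy-3,5-dimethoxyphenyl)-6,8-dimethoxychromen-4-one | COc1cc(-c2coc3c(OC)c(O)c(OC)cc3c2=O)cc(OC)c1O | intermediate
8 | iodomethane | CI | starting material
9 | 6,7,8-trimethoxy-3-(3,4,5-trimethoxyphenyl)chromen-4-one | COc1cc(-c2coc3c(OC)c(OC)c(OC)cc3c2=O)cc(OC)c1OC | target

**Step count and risks**

Total step count: 3. Longest linear sequence: 3 steps (1 to 3 to 7 to 9).

Steps most likely to fail, riskiest first:

Step 2. The danger is irreversible cleavage of ring C. Methoxide, or hydroxide from base that is not dry, adds at C2, the pyranone opens, and the C2 carbon is lost as formate by retro-Claisen cleavage before all four bromides have been exchanged. The fallback sets out from 3 and makes this opening deliberate, ahead of the copper step. Hot aqueous NaOH, the classical alkaline degradation of an isoflavone to its deoxybenzoin, should give 1-(3,5-dibromo-2,4-dihydroxyphenyl)-2-(3,5-dibromo-4-hydroxyphenyl)ethanone F1, which has no pyranone left to lose. The same CuBr/NaOMe exchange under nitrogen should then form the identical four C–O bonds on this robust ketone and give 1-(2,4-dihydroxy-3,5-dimethoxyphenyl)-2-(4-hydroxy-3,5-dimethoxyphenyl)ethanone F2. Ring C is finally rebuilt with one carbon from DMF (BF3·OEt2, DMF, MsCl, 60 to 70 °C). This is a Vilsmeier-type formylation of the activated methylene followed by cyclisation through the only hydroxyl ortho to the ketone, and it tolerates free phenols. The fallback comes back to the route at 7.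

Step 1. The bromination may stop short of the fourth substitution, because partly brominated phenols precipitate from acetic acid and C6 is the slowest site. Bromine or HBr may also add across the C2–C3 double bond under forcing conditions. The fallback sets out from 1 and changes the halogen and the medium. N-iodosuccinimide (4.4 equiv) in DMF at room temperature is a homogeneous, phenol-directed iodination with a milder electrophile that should not add to the enone. It should give 7-hydroxy-3-(4-hydroxy-3,5-diiodophenyl)-6,8-diiodochromen-4-one F3. The four aryl iodides, the more reactive partners in Ullmann-type exchange, are then treated with CuBr/NaOMe as in step 2, and the fallback comes back to the route at 7.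

Step 3. The alkylation may stall at the mono-ether stage, because each phenoxide is shielded by two ortho methoxy groups and the dipotassium salt is poorly soluble in acetone. The fallback sets out from 3 and reverses the order of the last two operations. The acidic, fully ionised dibromophenols of 3 are O-methylated first (MeI, K2CO3, DMF) to 6,8-dibromo-3-(3,5-dibromo-4-methoxyphenyl)-7-methoxychromen-4-one F4. The CuBr/NaOMe exchange on F4 then installs the remaining four methoxy groups. The C7 phenoxide is absent here, so the pyranone relies on strictly dry methoxide and an acidic work-up that recloses any C2 adduct. The fallback comes back to the route at 9.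

**Further compounds**

F1 | step 2 | 1-(3,5-dibromo-2,4-dihydroxyphenyl)-2-(3,5-dibromo-4-hydroxyphenyl)ethanone | O=C(Cc1cc(Br)c(O)c(Br)c1)c1cc(Br)c(O)c(Br)c1O
F2 | step 2 | 1-(2,4-dihydroxy-3,5-dimethoxyphenyl)-2-(4-hydroxy-3,5-dimethoxyphenyl)ethanone | O=C(Cc1cc(OC)c(O)c(OC)c1)c1cc(OC)c(O)c(OC)c1O
F3 | step 1 | 7-hydroxy-3-(4-hydroxy-3,5-diiodophenyl)-6,8-diiodochromen-4-one | O=c1c(-c2cc(I)c(O)c(I)c2)coc2c(I)c(O)c(I)cc12
F4 | step 3 | 6,8-dibromo-3-(3,5-dibromo-4-methoxyphenyl)-7-methoxychromen-4-one | COc1c(Br)cc2c(=O)c(-c3cc(Br)c(OC)c(Br)c3)coc2c1Br
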